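## The problem

Sideroxylonal A (31) is a 2-arylchroman in which ring A (fused through O1–C8a and C4–C4a) and ring B (on C2) are both phloroglucinols carrying two formyl groups. The pyran ring holds three contiguous stereocentres, C2 (R, aryl), C3 (R, isopropyl) and C4 (S, 2-methylpropyl), arranged 2,3-trans and 3,4-cis. C2 is a benzylic ether carbon flanked by three ring B oxygens and can ionise and epimerise, so its C–O bond should be made once, early, and never broken again. The 3,4-cis relation is the less stable one wherever C4 is enolisable and has to be fixed kinetically. Only C2 lends itself to catalytic asymmetric synthesis (addition to an aryl aldehyde); C3 and C4 must be relayed from it, and because the two branched groups on C3 are alike in size this relay needs a ring. Four aldehydes and five phenols will not survive organolithium, hydride or Lewis-acid steps, so the formyl carbons must travel as esters or enter late, and the phenols as ethers. The enabling feature is ring A itself: oxygen on C5, C7 and C8a alternates with carbon on C4a, C6 and C8, and the saturated chain O1–C2–C3–C4 joins the two fusion atoms. A 2-pyranone bound through its C6 oxygen (the future O1) and an oxygen-bearing alkyne on C4 therefore map onto ring A atom for atom: the pyranone supplies C8a, C8, C7 and C6 with O1, the C7 oxygen and the C6 carboxyl carbon, the ynol ether supplies C4a and C5 with its oxygen, and the pyranone carbonyl leaves as CO2.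

## Retrosynthesis

**31 back to 28 (no skeletal bond).** The five phenols are traced to four methyl ethers and one free phenol (30), and the four formyl groups to benzylic alcohols (29) and then to three esters and one aldehyde (28). Esters are preferred to aldehydes on ring B because they survive the organometallic steps, are hindered enough to resist them, and withdraw electrons from the benzylic C2 position. The forward steps are demethylation ortho to carbonyl groups, a benzylic oxidation and a hydride reduction.

**28 back to 26 (C8–CHO).** The C8 formyl bond is cut to phenol 27 and its silyl ether 26. The neighbouring option, carrying C8 as a second ester on the pyranone, was set aside: a 3,5-diester 6-chloropyranone has no short preparation, and a geminal pair of esters beside the tether oxygen makes ring closure of any opened form ambiguous. C8 is the only unsubstituted aromatic carbon in 27, so an electrophilic formylation has no choice of site.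

**26 back to 24 (C4a–C8a and C5–C6; key step).** Both bonds are cut at once, opening ring A and the pyran ring to the 6-alkoxy-2-pyranone 24 tethered to a silyl ynol ether. Against closing O1–C2 by substitution (which endangers C2) or C4–C4a by Friedel–Crafts alkylation (ring A deactivated, C4 epimerisable), this cut leaves all three stereocentres as spectators and delivers ring A with every substituent in place. The forward reaction must be regioselective, which the four-atom tether and the matched polarity provide, and must outrun decomposition of two sensitive functions.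

**24 back to 18 and 22 (O1–C8a).** The ether bond is cut between the C2 oxygen and pyranone C6, giving alcohol 18 and chloropyranone 22. The C2–O bond is not touched, so the configuration of C2 is carried over. The forward step is an addition–elimination at a vinylogous acyl chloride that must tolerate the ynol ether; this is why the pyranone is attached last and in one mild operation.

**22 back to 19.** The pyranone is the O-methyl ether of 21, the methanolysis product of the self-condensation dimer 20 of malonyl dichloride (19). Two steps from a commercial C3 unit are all that is needed.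

**18 back to 15 (the bond from C4 to the alkyne carbon).** The ynol ether and the free C2 hydroxyl are traced together to γ-lactone 15. Homologation of the lactone carbonyl inserts the future C4a, turns the carbonyl into the ynol oxygen of C5 and releases the ring oxygen as the C2 alkoxide. The lactone is far simpler than 18 and holds the stereotriad in a five-membered ring. The forward step must not enolise C4.

**15 back to 9 and 10 (C4–H, the C4 side-chain bond and C3–isopropyl).** C4 is set by hydrogenation of alkylidene lactone 14 from the face away from the C3 isopropyl group. 14 comes from aldol adduct 12, which is made from butenolide 9 by conjugate addition of an isopropyl cuprate anti to the C2 aryl group and trapping with 2-methylpropanal (10). Acyclic alternatives were rejected because the C3 substituents do not differentiate the faces of an acyclic C4. The ring passes chirality from C2 to C3 to C4.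

**9 back to 5 and 6 (C2–C3).** The butenolide is the lactone of the cis-reduced adduct 7 of methyl propiolate (6) and ring B aldehyde 5. A catalytic asymmetric alkynylation sets C2, the only stereocentre made under reagent control.

**5 back to 1.** Aldehyde 5 is reached from 1,3,5-trimethoxybenzene (1) by twofold formylation (2), oxidation (3), esterification (4) and a third formylation at the one remaining position.

## Roads not taken

**Alternative 1:** The cut is at C4–C4a and C3–C4, with no ring formed. Boronic ester A1 of ring A would be homologated in one flask, first with the lithiated carbamate A2 and then with the lithiated benzoate A3, each under control of a chiral diamine, to give boronic ester A4 with boron on C3. Its merit is reagent control: each centre is chosen independently, so the 3,4-cis relation is obtained without fighting thermodynamics, and the chemistry is established. The weak points lie in this target. A1 is a di-ortho-substituted aryl boronate, and the second insertion must take place at a hindered benzylic boronate with an isopropyl-bearing carbenoid, among the slowest cases. A4 also stops short of the real difficulties: C2 with ring B and its oxygen, the O1–C8a bond to an aryl carbon that bears only a methyl ether, and four formylations remain. Closing the pyran would then require substitution at benzylic C2. In control of C3 and C4 this road is better than the chosen plan, whose C4 depends on a substrate-directed hydrogenation. The chosen plan sets against it a key step that closes both rings with the oxygen pattern and one carboxyl carbon in place, and a C2–O bond that is made once by catalysis.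

**Alternative 2:** The cut is at O1–C8a, C4–C4a and O1–C2. The aryne released from A5 would add across the carbonyl group of enone A6; the benzoxete would open to an ortho-quinone methide and reclose to 2H-chromene A7. It is the shortest of all the plans: three bonds and the pyran ring arise from two simple pieces, and the methoxy group next to the aryne directs the oxygen to C8a as required. Its weakness is stereochemistry. A7 is racemic at C2 with no handle for induction, and the tetrasubstituted C3=C4 alkene must be reduced. Syn addition gives the correct 3,4-cis relation, but delivery from the face away from the C2 aryl group gives 2,3-cis, the wrong one. Four formyl groups would then have to be introduced on a compound whose C2 ether is flanked by an unprotected trimethoxyphenyl ring. In step count this road is clearly better; the chosen plan answers with control of relative and absolute configuration and with three of the four formyl carbons carried in from the start.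

**Alternative 3:** The cut is at O1–C2. A flavin-dependent 4-alkylphenol oxidase would dehydrogenate the C2 methylene of diarylpropane A8 to a ring B quinone methide, which the ring A hydroxyl captures to give hexahydroxychroman A9. The merits are real: no protecting groups, mild aqueous conditions, and a closure that probably mirrors the biogenesis. The weak points are the substrate and what follows. Known enzymes of this family take small para-alkylphenols, whereas A8 has two ortho hydroxyls on ring B and a doubly branched chain at the reacting carbon, so an engineered enzyme would be needed. Capture of the quinone methide may occur outside the active site, leaving C2 to substrate control. A8 still needs C3 and C4 set, and A9 is an air-sensitive hexaphenol awaiting fourfold formylation. If an enzyme accepted A8, this road would be shorter at the end and cleaner than the chosen plan. The chosen plan relies only on reagents available now, although its own key step is untested, and needs a single late formylation.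

Key step: step 14

Remark on the chemistry: the (R,R)-ProPhenol ligand is taken to give the (R)-carbinol in step 5; if the sense of induction is the reverse, the (S,S)-ligand is used and nothing else changes. ArB stands for the protected ring B, 2,4,6-trimethoxy-3,5-bis(methoxycarbonyl)phenyl.

## Route

Step 1
Reactants: 1 1,3,5-trimethoxybenzene
Product: 2 2,4,6-trimethoxybenzene-1,3-dicarbaldehyde
Conditions: Cl2CHOMe (3 equiv), TiCl4 (4 equiv), CH2Cl2, 0 → 40 °C; H2O
Reagents that add atoms: dichloromethyl methyl ether, COC(Cl)Cl; water, O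
Why: Rieche formylation; after the first formyl group the free positions are still ortho/para to three methoxy groups, so a second enters, while the third position is left for step 4.

Step 2
Reactants: 2 2,4,6-trimethoxybenzene-1,3-dicarbaldehyde
Product: 3 2,4,6-trimethoxybenzene-1,3-dicarboxylic acid
Conditions: NaClO2, NaH2PO4, 2-methylbut-2-ene, t-BuOH/H2O, 25 °C
Reagents that add atoms: sodium chlorite, [Na+].[O-]Cl=O
Why: Pinnick oxidation converts electron-rich aryl aldehydes to acids without Dakin-type loss of the formyl carbon; the alkene scavenges hypochlorite that would chlorinate the free ring position.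

Step 3
Reactants: 3 2,4,6-trimethoxybenzene-1,3-dicarboxylic acid
Product: 4 dimethyl 2,4,6-trimethoxybenzene-1,3-dicarboxylate
Conditions: MeI, K2CO3, DMF, 25 °C
Reagents that add atoms: iodomethane, CI
Why: O-alkylation of the carboxylates (SN2 at methyl) is independent of the steric hindrance that blocks acid-catalysed esterification of di-ortho-substituted benzoic acids.

Step 4
Reactants: 4 dimethyl 2,4,6-trimethoxybenzene-1,3-dicarboxylate
Product: 5 dimethyl 5-formyl-2,4,6-trimethoxybenzene-1,3-dicarboxylate (ArB–CHO)
Conditions: Cl2CHOMe, TiCl4, CH2Cl2, −10 → 25 °C; H2O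
Reagents that add atoms: dichloromethyl methyl ether, COC(Cl)Cl; water, O
Why: Rieche formylation at the single free position, which is ortho, ortho and para to methoxy groups and only meta to the two esters.

Step 5
Reactants: 5 dimethyl 5-formyl-2,4,6-trimethoxybenzene-1,3-dicarboxylate; 6 methyl propiolate
Product: 7 methyl (4R)-4-hydroxy-4-ArB-but-2-ynoate
Conditions: ZnMe2 (3 equiv), (R,R)-ProPhenol (20 mol%), Ph3PO (40 mol%), toluene, 4 °C; aq. NH4Cl
Reagents that add atoms: none
Why: Zinc–ProPhenol-catalysed asymmetric alkynylation of an aldehyde with a propiolate; the dinuclear zinc complex binds the non-enolisable, electron-poor aldehyde and delivers the zinc acetylide to its Re face, which sets C2 (R), the only centre made under reagent control.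

Step 6
Reactants: 7 methyl (4R)-4-hydroxy-4-ArB-but-2-ynoate
Product: 9 (5R)-5-ArB-furan-2(5H)-one, via (Z)-hydroxy enoate 8 (not isolated)
Conditions: H2 (1 atm), Pd/CaCO3 poisoned with Pb(OAc)2, quinoline, EtOAc, 25 °C; then camphorsulfonic acid (cat.), CH2Cl2, 25 °C
Reagents that add atoms: none
Why: cis-Semihydrogenation of the ynoate places hydroxyl and ester on the same side of the alkene, and acid-catalysed lactonisation follows; the carbinol centre is untouched and no base is present that could enolise the butenolide.

Step 7
Reactants: 9 (5R)-5-ArB-furan-2(5H)-one; 10 2-methylpropanal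
Product: 12 (3S,4R,5R)-5-ArB-3-(1-hydroxy-2-methylpropyl)-4-(propan-2-yl)oxolan-2-one (both carbinol epimers), via lithium enolate 11 (not isolated)
Conditions: i-Pr2CuLi (from i-PrLi and CuI), Et2O/THF, −78 °C; then 10, −78 °C; aq. NH4Cl
Reagents that add atoms: lithium diisopropylcuprate, [Li+].CC(C)[Cu-]C(C)C
Why: Conjugate addition of a lithium dialkylcuprate to a γ-substituted butenolide occurs anti to the γ-substituent, here the bulky ortho-disubstituted aryl group, which sets C3 (R) trans to C2. The enolate is trapped by the aldehyde anti to the new isopropyl group (tandem conjugate addition–aldol); the two centres of the hydroxyalkyl arm are removed in steps 8 and 9. The hindered ArB esters are not attacked at −78 °C.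

Step 8
Reactants: 12 (3S,4R,5R)-5-ArB-3-(1-hydroxy-2-methylpropyl)-4-(propan-2-yl)oxolan-2-one
Product: 14 (3E,4R,5R)-5-ArB-3-(2-methylpropylidene)-4-(propan-2-yl)oxolan-2-one, via methanesulfonate 13 (not isolated)
Conditions: MsCl, Et3N, CH2Cl2, 0 °C; then DBU, 25 °C
Reagents that add atoms: none
Why: Mesylation and E1cB elimination of the β-sulfonyloxy lactone give the conjugated exocyclic alkene; either alkene geometry serves in step 9.

Step 9
Reactants: 14 (3E,4R,5R)-5-ArB-3-(2-methylpropylidene)-4-(propan-2-yl)oxolan-2-one
Product: 15 (3S,4R,5R)-5-ArB-3-(2-methylpropyl)-4-(propan-2-yl)oxolan-2-one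
Conditions: H2 (1 atm), Rh/Al2O3 (5%), EtOAc, 25 °C
Reagents that add atoms: none
Why: Heterogeneous hydrogenation of α-alkylidene-β-substituted γ-butyrolactones delivers hydrogen to the face opposite the adjacent β-substituent, so the new C4–H bond is trans to the isopropyl group and the 2-methylpropyl group ends cis to it (C4 S, the kinetic arrangement). Rh/Al2O3 is chosen to avoid hydrogenolysis of the benzylic lactone C–O bond.

Step 10
Reactants: 15 (3S,4R,5R)-5-ArB-3-(2-methylpropyl)-4-(propan-2-yl)oxolan-2-one
Product: 18 dimethyl 5-[(1R,2R,3S)-1-hydroxy-5-methyl-2-(propan-2-yl)-3-({[tri(propan-2-yl)silyl]oxy}ethynyl)hexyl]-2,4,6-trimethoxybenzene-1,3-dicarboxylate, via dilithium dibromoenolate alkoxide 16 (not isolated), via dilithium ynolate alkoxide 17 (not isolated)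
Conditions: CH2Br2, LiTMP (lithium 2,2,6,6-tetramethylpiperidide), THF, −78 °C; LiN(SiMe3)2; n-BuLi, −78 → 20 °C; then i-Pr3SiCl (1.05 equiv), −78 → 0 °C; pH 7 buffer
Reagents that add atoms: dibromomethane, BrCBr; chlorotri(propan-2-yl)silane, CC(C)[Si](Cl)(C(C)C)C(C)C
Why: Kowalski ester homologation applied to a lactone: LiCHBr2 adds to the carbonyl group, the ring opens, and the dibromoenolate 16 undergoes Br/Li exchange and 1,2-shift of the C4 carbon with retention to give ynolate 17. The bulky chlorosilane silylates the ynolate oxygen and not the hindered secondary lithium alkoxide, so one operation inserts the future C4a, makes the ynol ether and frees the C2 oxygen. Carbonyl addition and deprotonation at CHBr2 outrun enolisation at C4, and di-ortho-substituted benzoates resist organolithiums at −78 °C.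

Step 11
Reactants: 19 malonyl dichloride
Product: 21 methyl 6-chloro-4-hydroxy-2-oxo-2H-pyran-3-carboxylate, via pyranone acid chloride 20 (not isolated)
Conditions: neat, 25 °C, moisture excluded; then MeOH (1 equiv), CH2Cl2, 0 °C
Reagents that add atoms: methanol, CO
Why: Malonyl dichloride self-condenses through chlorocarbonylketene to the known pyranone acid chloride 20 ([4+2]-type dimerisation with loss of HCl); the acyl chloride is far more reactive toward methanol than the vinylogous 6-chloride.

Step 12
Reactants: 21 methyl 6-chloro-4-hydroxy-2-oxo-2H-pyran-3-carboxylate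
Product: 22 methyl 6-chloro-4-methoxy-2-oxo-2H-pyran-3-carboxylate
Conditions: Me3SiCHN2, toluene/MeOH, 0 °C
Reagents that add atoms: (trimethylsilyl)diazomethane, C[Si](C)(C)C=[N+]=[N-]
Why: The 4-hydroxyl of a 4-hydroxy-2-pyranone is a vinylogous carboxylic acid and is O-methylated by diazomethane generated in situ, under neutral conditions that leave the 6-chloride intact.

Step 13
Reactants: 18 dimethyl 5-[(1R,2R,3S)-1-hydroxy-5-methyl-2-(propan-2-yl)-3-({[tri(propan-2-yl)silyl]oxy}ethynyl)hexyl]-2,4,6-trimethoxybenzene-1,3-dicarboxylate; 22 methyl 6-chloro-4-methoxy-2-oxo-2H-pyran-3-carboxylate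
Product: 24 methyl 6-{[(1R,2R,3S)-1-ArB-5-methyl-2-(propan-2-yl)-3-({[tri(propan-2-yl)silyl]oxy}ethynyl)hexyl]oxy}-4-methoxy-2-oxo-2H-pyran-3-carboxylate, via sodium alkoxide 23 (not isolated)
Conditions: NaN(SiMe3)2 (1.0 equiv), THF, −78 °C; then 22, −78 → −20 °C; pH 7 buffer; crude product used directly
Reagents that add atoms: none
Why: Addition–elimination of an alkoxide at C6 of a 6-chloro-2-pyranone, a vinylogous acyl chloride whose chlorine is known to be displaced by oxygen and nitrogen nucleophiles. C6 is the most electrophilic site because C2 and the ester are deactivated by the push–pull 4-methoxy enol ether. The C2–O bond is not broken, so C2 keeps its configuration, and the ynol ether tolerates the base at low temperature.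

Step 14
Reactants: 24 methyl 6-{[(1R,2R,3S)-1-ArB-5-methyl-2-(propan-2-yl)-3-({[tri(propan-2-yl)silyl]oxy}ethynyl)hexyl]oxy}-4-methoxy-2-oxo-2H-pyran-3-carboxylate
Product: 26 methyl (2R,3R,4S)-2-ArB-7-methoxy-4-(2-methylpropyl)-3-(propan-2-yl)-5-{[tri(propan-2-yl)silyl]oxy}-3,4-dihydro-2H-chromene-6-carboxylate, via bicyclic lactone 25 (not isolated)
Conditions: toluene (0.01 M), 2,6-di-tert-butyl-4-methylpyridine (0.2 equiv), 110 °C
Reagents that add atoms: none
Why: Proposed new method: an intramolecular inverse-electron-demand [4+2] cycloaddition is proposed in which the nucleophilic alkyne carbon (the one bound to C4) attacks the acetal-like pyranone C6 while the ester-bearing pyranone C3 closes onto the silyloxy-substituted alkyne carbon, giving bicyclic lactone 25, which loses CO2 by retro-[4+2] so that ring A is formed directly as an arene. The closest known reaction types are the thermal intramolecular Diels–Alder reaction of 2-pyranones with tethered alkynes with loss of CO2 and the intermolecular inverse-demand addition of ynamines and ketene acetals to 2-pyranone-3-carboxylates; a silyl ynol ether has not been shown as the tethered partner of a 6-alkoxy-2-pyranone. The pyran ring closes as the six-membered tether ring of the cycloaddition through the C4a–C8a bond (6-exo attack of the alkyne carbon on pyranone C6), and ring A closes through the second bond, C5–C6, and becomes aromatic on decarboxylation. No stereocentre is created in 26: the two bridgehead centres of 25 vanish with CO2, so both facial diastereomers of 25 converge, and C2, C3 and C4 are spectators. Regiochemistry is the only selectivity needed; the four-atom tether O1–C2–C3–C4 allows only the union of C6 with the inner alkyne carbon, and the polarity of both partners agrees with it. Dilution suppresses bimolecular reaction, the hindered base removes traces of acid that would protonate the ynol ether or ionise the benzylic pyranyl ether, and the temperature stays below that at which triisopropylsilyl ynol ethers rearrange to silylketenes.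

Step 15
Reactants: 26 methyl (2R,3R,4S)-2-ArB-7-methoxy-4-(2-methylpropyl)-3-(propan-2-yl)-5-{[tri(propan-2-yl)silyl]oxy}-3,4-dihydro-2H-chromene-6-carboxylate
Product: 27 methyl (2R,3R,4S)-2-ArB-5-hydroxy-7-methoxy-4-(2-methylpropyl)-3-(propan-2-yl)-3,4-dihydro-2H-chromene-6-carboxylate
Conditions: Bu4NF, AcOH, THF, 0 °C
Reagents that add atoms: none
Why: Fluoride cleaves the aryl silyl ether; the acetic acid buffer keeps the medium from opening the chroman, and the phenol is held by a hydrogen bond to the C6 ester.

Step 16
Reactants: 27 methyl (2R,3R,4S)-2-ArB-5-hydroxy-7-methoxy-4-(2-methylpropyl)-3-(propan-2-yl)-3,4-dihydro-2H-chromene-6-carboxylate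
Product: 28 methyl (2R,3R,4S)-2-ArB-8-formyl-5-hydroxy-7-methoxy-4-(2-methylpropyl)-3-(propan-2-yl)-3,4-dihydro-2H-chromene-6-carboxylate
Conditions: Cl2CHOMe, TiCl4, CH2Cl2, −78 → 0 °C; H2O
Reagents that add atoms: dichloromethyl methyl ether, COC(Cl)Cl; water, O
Why: Rieche formylation of a phenol: C8 is the only unsubstituted aromatic carbon in the molecule (ring B is hexasubstituted) and is para to the phenol and ortho to two ether oxygens. Low temperature and the ester-deactivated ring B guard the C2–O1 bond against Lewis-acid ionisation.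

Step 17
Reactants: 28 methyl (2R,3R,4S)-2-ArB-8-formyl-5-hydroxy-7-methoxy-4-(2-methylpropyl)-3-(propan-2-yl)-3,4-dihydro-2H-chromene-6-carboxylate
Product: 29 (2R,3R,4S)-2-[3,5-bis(hydroxymethyl)-2,4,6-trimethoxyphenyl]-6,8-bis(hydroxymethyl)-7-methoxy-4-(2-methylpropyl)-3-(propan-2-yl)-3,4-dihydro-2H-chromen-5-ol
Conditions: LiAlH4, THF, 0 → 25 °C; aq. potassium sodium tartrate
Reagents that add atoms: none
Why: LiAlH4 reduces the three esters and the aldehyde to primary benzylic alcohols; di-ortho-substituted benzoates yield to this small hydride. The temperature is held at or below 25 °C to avoid over-reduction of the ortho-hydroxybenzyl alcohol through a quinone methide.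

Step 18
Reactants: 29 (2R,3R,4S)-2-[3,5-bis(hydroxymethyl)-2,4,6-trimethoxyphenyl]-6,8-bis(hydroxymethyl)-7-methoxy-4-(2-methylpropyl)-3-(propan-2-yl)-3,4-dihydro-2H-chromen-5-ol
Product: 30 (2R,3R,4S)-2-(3,5-diformyl-2,4,6-trimethoxyphenyl)-5-hydroxy-7-methoxy-4-(2-methylpropyl)-3-(propan-2-yl)-3,4-dihydro-2H-chromene-6,8-dicarbaldehyde
Conditions: MnO2 (activated, excess), CH2Cl2/acetone, 25 °C
Reagents that add atoms: none
Why: MnO2 oxidises benzylic alcohols to aldehydes without going on to acids; each formyl group formed deactivates its ring toward oxidation of the phenol.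

Step 19
Reactants: 30 (2R,3R,4S)-2-(3,5-diformyl-2,4,6-trimethoxyphenyl)-5-hydroxy-7-methoxy-4-(2-methylpropyl)-3-(propan-2-yl)-3,4-dihydro-2H-chromene-6,8-dicarbaldehyde
Product: 31 sideroxylonal A, (2R,3R,4S)-2-(3,5-diformyl-2,4,6-trihydroxyphenyl)-5,7-dihydroxy-4-(2-methylpropyl)-3-(propan-2-yl)-3,4-dihydro-2H-chromene-6,8-dicarbaldehyde
Conditions: BBr3, CH2Cl2, −78 → 0 °C; H2O
Reagents that add atoms: none
Why: BBr3 cleaves aryl methyl ethers; all four methoxy groups are ortho to a formyl group, so chelation of boron to the carbonyl oxygen speeds their cleavage at low temperature. The C2–O1 bond, deactivated by the two formyl groups of ring B, should keep its configuration under these conditions.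

## Compound list

1 | 1,3,5-trimethoxybenzene | COc1cc(OC)cc(OC)c1 | starting material
2 | 2,4,6-trimethoxybenzene-1,3-dicarbaldehyde | O=Cc1c(OC)c(C=O)c(OC)cc1OC | intermediate
3 | 2,4,6-trimethoxybenzene-1,3-dicarboxylic acid | OC(=O)c1c(OC)c(C(=O)O)c(OC)cc1OC | intermediate
4 | dimethyl 2,4,6-trimethoxybenzene-1,3-dicarboxylate | COC(=O)c1c(OC)c(C(=O)OC)c(OC)cc1OC | intermediate
5 | dimethyl 5-formyl-2,4,6-trimethoxybenzene-1,3-dicarboxylate (ArB–CHO) | O=Cc1c(OC)c(C(=O)OC)c(OC)c(C(=O)OC)c1OC | intermediate
6 | methyl propiolate | C#CC(=O)OC | starting material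
7 | methyl (4R)-4-hydroxy-4-ArB-but-2-ynoate | COC(=O)C#C[C@H](c1c(OC)c(C(=O)OC)c(OC)c(C(=O)OC)c1OC)O | intermediate
8 | methyl (2Z,4R)-4-hydroxy-4-ArB-but-2-enoate | COC(=O)/C=C\[C@H](c1c(OC)c(C(=O)OC)c(OC)c(C(=O)OC)c1OC)O | intermediate
9 | (5R)-5-ArB-furan-2(5H)-one | O=C1C=C[C@H](c2c(OC)c(C(=O)OC)c(OC)c(C(=O)OC)c2OC)O1 | intermediate
10 | 2-methylpropanal | CC(C)C=O | starting material
11 | lithium (4R,5R)-5-ArB-4-(propan-2-yl)-4,5-dihydrofuran-2-olate | [Li+].[O-]C1=C[C@@H](C(C)C)[C@H](c2c(OC)c(C(=O)OC)c(OC)c(C(=O)OC)c2OC)O1 | intermediate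
12 | (3S,4R,5R)-5-ArB-3-(1-hydroxy-2-methylpropyl)-4-(propan-2-yl)oxolan-2-one, both carbinol epimers | CC(C)C(O)[C@@H]1[C@@H](C(C)C)[C@H](c2c(OC)c(C(=O)OC)c(OC)c(C(=O)OC)c2OC)OC1=O | intermediate
13 | methanesulfonate of 12, (3S,4R,5R), both epimers at the sulfonyloxy carbon | CC(C)C(OS(C)(=O)=O)[C@@H]1[C@@H](C(C)C)[C@H](c2c(OC)c(C(=O)OC)c(OC)c(C(=O)OC)c2OC)OC1=O | intermediate
14 | (3E,4R,5R)-5-ArB-3-(2-methylpropylidene)-4-(propan-2-yl)oxolan-2-one | CC(C)/C=C1/C(=O)O[C@@H](c2c(OC)c(C(=O)OC)c(OC)c(C(=O)OC)c2OC)[C@@H]1C(C)C | intermediate
15 | (3S,4R,5R)-5-ArB-3-(2-methylpropyl)-4-(propan-2-yl)oxolan-2-one | CC(C)C[C@H]1[C@@H](C(C)C)[C@H](c2c(OC)c(C(=O)OC)c(OC)c(C(=O)OC)c2OC)OC1=O | intermediate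
16 | dilithium alkoxide–enolate of the ring-opened 1,1-dibromomethyl ketone, Li2[ArB–CH(O)–CH(i-Pr)–CH(i-Bu)–C(O)=CBr2], stereocentres as in 15 | [Li+].[Li+].CC(C)C[C@H](C([O-])=C(Br)Br)[C@@H](C(C)C)[C@H](c1c(OC)c(C(=O)OC)c(OC)c(C(=O)OC)c1OC)[O-] | intermediate
17 | dilithium alkoxide–ynolate, Li2[ArB–CH(O)–CH(i-Pr)–CH(i-Bu)–C≡C–O], stereocentres as in 18 | [Li+].[Li+].CC(C)C[C@H](C#C[O-])[C@@H](C(C)C)[C@H](c1c(OC)c(C(=O)OC)c(OC)c(C(=O)OC)c1OC)[O-] | intermediate
18 | dimethyl 5-[(1R,2R,3S)-1-hydroxy-5-methyl-2-(propan-2-yl)-3-({[tri(propan-2-yl)silyl]oxy}ethynyl)hexyl]-2,4,6-trimethoxybenzene-1,3-dicarboxylate | CC(C)C[C@H](C#CO[Si](C(C)C)(C(C)C)C(C)C)[C@@H](C(C)C)[C@H](c1c(OC)c(C(=O)OC)c(OC)c(C(=O)OC)c1OC)O | intermediate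
19 | malonyl dichloride (propanedioyl dichloride) | O=C(Cl)CC(=O)Cl | starting material
20 | 6-chloro-4-hydroxy-2-oxo-2H-pyran-3-carbonyl chloride | O=C(Cl)c1c(O)cc(Cl)oc1=O | intermediate
21 | methyl 6-chloro-4-hydroxy-2-oxo-2H-pyran-3-carboxylate | COC(=O)c1c(O)cc(Cl)oc1=O | intermediate
22 | methyl 6-chloro-4-methoxy-2-oxo-2H-pyran-3-carboxylate | COC(=O)c1c(OC)cc(Cl)oc1=O | intermediate
23 | sodium alkoxide of 18 | [Na+].CC(C)C[C@H](C#CO[Si](C(C)C)(C(C)C)C(C)C)[C@@H](C(C)C)[C@H](c1c(OC)c(C(=O)OC)c(OC)c(C(=O)OC)c1OC)[O-] | intermediate
24 | methyl 6-{[(1R,2R,3S)-1-ArB-5-methyl-2-(propan-2-yl)-3-({[tri(propan-2-yl)silyl]oxy}ethynyl)hexyl]oxy}-4-methoxy-2-oxo-2H-pyran-3-carboxylate | CC(C)C[C@H](C#CO[Si](C(C)C)(C(C)C)C(C)C)[C@@H](C(C)C)[C@H](c1c(OC)c(C(=O)OC)c(OC)c(C(=O)OC)c1OC)Oc1cc(OC)c(C(=O)OC)c(=O)o1 | intermediate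
25 | bicyclic lactone (2-oxabicyclo[2.2.2]octadienone fused to the dihydropyran; either configuration at the two bridgeheads; C2, C3, C4 as in 26) | CC(C)C[C@@H]1C2=C(O[Si](C(C)C)(C(C)C)C(C)C)C3(C(=O)OC)C(OC)=CC2(OC3=O)O[C@@H](c2c(OC)c(C(=O)OC)c(OC)c(C(=O)OC)c2OC)[C@@H]1C(C)C | intermediate
26 | methyl (2R,3R,4S)-2-ArB-7-methoxy-4-(2-methylpropyl)-3-(propan-2-yl)-5-{[tri(propan-2-yl)silyl]oxy}-3,4-dihydro-2H-chromene-6-carboxylate | CC(C)C[C@@H]1c2c(O[Si](C(C)C)(C(C)C)C(C)C)c(C(=O)OC)c(OC)cc2O[C@@H](c2c(OC)c(C(=O)OC)c(OC)c(C(=O)OC)c2OC)[C@@H]1C(C)C | intermediate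
27 | methyl (2R,3R,4S)-2-ArB-5-hydroxy-7-methoxy-4-(2-methylpropyl)-3-(propan-2-yl)-3,4-dihydro-2H-chromene-6-carboxylate | CC(C)C[C@@H]1c2c(O)c(C(=O)OC)c(OC)cc2O[C@@H](c2c(OC)c(C(=O)OC)c(OC)c(C(=O)OC)c2OC)[C@@H]1C(C)C | intermediate
28 | methyl (2R,3R,4S)-2-ArB-8-formyl-5-hydroxy-7-methoxy-4-(2-methylpropyl)-3-(propan-2-yl)-3,4-dihydro-2H-chromene-6-carboxylate | CC(C)C[C@@H]1c2c(O)c(C(=O)OC)c(OC)c(C=O)c2O[C@@H](c2c(OC)c(C(=O)OC)c(OC)c(C(=O)OC)c2OC)[C@@H]1C(C)C | intermediate
29 | (2R,3R,4S)-2-[3,5-bis(hydroxymethyl)-2,4,6-trimethoxyphenyl]-6,8-bis(hydroxymethyl)-7-methoxy-4-(2-methylpropyl)-3-(propan-2-yl)-3,4-dihydro-2H-chromen-5-ol | CC(C)C[C@@H]1c2c(O)c(CO)c(OC)c(CO)c2O[C@@H](c2c(OC)c(CO)c(OC)c(CO)c2OC)[C@@H]1C(C)C | intermediate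
30 | (2R,3R,4S)-2-(3,5-diformyl-2,4,6-trimethoxyphenyl)-5-hydroxy-7-methoxy-4-(2-methylpropyl)-3-(propan-2-yl)-3,4-dihydro-2H-chromene-6,8-dicarbaldehyde | CC(C)C[C@@H]1c2c(O)c(C=O)c(OC)c(C=O)c2O[C@@H](c2c(OC)c(C=O)c(OC)c(C=O)c2OC)[C@@H]1C(C)C | intermediate
31 | sideroxylonal A | CC(C)C[C@@H]1c2c(O)c(C=O)c(O)c(C=O)c2O[C@@H](c2c(O)c(C=O)c(O)c(C=O)c2O)[C@@H]1C(C)C | target

## Step count and least certain steps

Total: 19 steps. Longest linear sequence: 17 steps (steps 1–10 and 13–19); steps 11 and 12 make the pyranone.

**Step 14 (key step).** The most likely failure is heterolysis of the benzylic C2–O bond of 24 on heating, since the pyranone oxide is a good leaving group. Rearrangement or protonation of the silyl ynol ether before it can add is the second danger. In either case no cycloadduct forms. The fallback uses known chemistry, sets out from 18 and returns at 29. Alcohol 18 is heated with 3-methoxycyclobut-2-en-1-one (toluene, 80 → 110 °C) in a Danheiser benzannulation. The vinylketene adds to the ynol ether and the sequence of electrocyclic steps gives the resorcinol monosilyl ether F1, in which the side chain sits between the new phenol (C8a) and the silyloxy group (C5). Acid-catalysed cyclodehydration of F1 (TsOH cat., CH2Cl2) closes O1–C2 through the benzylic cation to chroman F2. The 2,3-trans isomer is expected because the cation is attacked anti to the isopropyl group and this isomer is also the more stable. Desilylation with Bu4NF gives phenol F3, twofold Rieche formylation at C6 and C8 gives dialdehyde F4, and LiAlH4 reduces F4 to 29. This detour gives up reagent-independent retention at C2, which is its price.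

**Step 10.** The likely failures are enolisation of the lactone at C4 by the amide base, which would epimerise C4 to the more stable trans lactone, and attack of the organolithiums on the ArB esters. The fallback sets out from 15 and returns at 18. i-Bu2AlH (CH2Cl2, −78 °C) reduces 15 to lactol F5. The Ohira–Bestmann reagent (dimethyl (1-diazo-2-oxopropyl)phosphonate, K2CO3, MeOH) converts F5 to the hydroxy alkyne F6. Double deprotonation with LiN(SiMe3)2 and oxidation of the acetylide with t-BuOOLi gives ynolate 17, which is silylated with i-Pr3SiCl to 18. This avoids carbenoid chemistry at the cost of two steps and of an aldehyde intermediate that is epimerisable at C4.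

**Step 13.** The likely failures are attack of the hindered alkoxide at C2 of the pyranone with ring opening, or loss of the acid-sensitive ynol ether while the ether is being made and handled. The fallback removes the ynol ether from this step; it sets out from 15 and returns at 27. Lactone 15 is taken through F5 to alkyne F6 as described for step 10. The sodium alkoxide of F6 is coupled with 22, now without any constraint from an ynol ether, to give pyranyl ether F7. Dehydrogenative borylation of the terminal alkyne with pinacolborane (Zn(OTf)2 cat., pyridine) gives alkynyl boronate F8. The intramolecular Diels–Alder reaction of the pyranone with the alkynyl boronate, a known pairing, followed by loss of CO2, gives aryl boronate F9 with boron on C5. Oxidation with NaBO3 gives phenol 27. The alkynyl boronate is a poorer dienophile than the ynol ether and will need a higher temperature.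

**Step 9.** The likely failure is poor facial selectivity, because the C2 aryl group lies on the face opposite the isopropyl group and may hinder the catalyst surface; hydrogenolysis of the benzylic C–O bond is the second risk. The fallback sets out from 14 and returns at 15. Conjugate reduction with LiBH(s-Bu)3 (THF, −78 °C) gives lithium enolate F10, which is protonated under kinetic control by 2,6-di-tert-butyl-4-methylphenol. A proton is far smaller than a catalyst surface and is steered mainly by the adjacent isopropyl group, so it should enter anti to it and give the same cis lactone.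

## Further compounds

F1 | step 14 | dimethyl 5-[(1R,2R,3S)-1-hydroxy-3-(2-hydroxy-4-methoxy-6-{[tri(propan-2-yl)silyl]oxy}phenyl)-5-methyl-2-(propan-2-yl)hexyl]-2,4,6-trimethoxybenzene-1,3-dicarboxylate | CC(C)C[C@H](c1c(O)cc(OC)cc1O[Si](C(C)C)(C(C)C)C(C)C)[C@@H](C(C)C)[C@H](c1c(OC)c(C(=O)OC)c(OC)c(C(=O)OC)c1OC)O
F2 | step 14 | (2R,3R,4S)-2-ArB-7-methoxy-4-(2-methylpropyl)-3-(propan-2-yl)-5-{[tri(propan-2-yl)silyl]oxy}-3,4-dihydro-2H-chromene | CC(C)C[C@@H]1c2c(O[Si](C(C)C)(C(C)C)C(C)C)cc(OC)cc2O[C@@H](c2c(OC)c(C(=O)OC)c(OC)c(C(=O)OC)c2OC)[C@@H]1C(C)C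
F3 | step 14 | (2R,3R,4S)-2-ArB-7-methoxy-4-(2-methylpropyl)-3-(propan-2-yl)-3,4-dihydro-2H-chromen-5-ol | CC(C)C[C@@H]1c2c(O)cc(OC)cc2O[C@@H](c2c(OC)c(C(=O)OC)c(OC)c(C(=O)OC)c2OC)[C@@H]1C(C)C
F4 | step 14 | (2R,3R,4S)-2-ArB-5-hydroxy-7-methoxy-4-(2-methylpropyl)-3-(propan-2-yl)-3,4-dihydro-2H-chromene-6,8-dicarbaldehyde | CC(C)C[C@@H]1c2c(O)c(C=O)c(OC)c(C=O)c2O[C@@H](c2c(OC)c(C(=O)OC)c(OC)c(C(=O)OC)c2OC)[C@@H]1C(C)C
F5 | step 10 | (3S,4R,5R)-5-ArB-3-(2-methylpropyl)-4-(propan-2-yl)oxolan-2-ol (lactol, both anomers) | CC(C)C[C@H]1[C@@H](C(C)C)[C@H](c2c(OC)c(C(=O)OC)c(OC)c(C(=O)OC)c2OC)OC1O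
F6 | step 10 | dimethyl 5-[(1R,2R,3S)-3-ethynyl-1-hydroxy-5-methyl-2-(propan-2-yl)hexyl]-2,4,6-trimethoxybenzene-1,3-dicarboxylate | CC(C)C[C@H](C#C)[C@@H](C(C)C)[C@H](c1c(OC)c(C(=O)OC)c(OC)c(C(=O)OC)c1OC)O
F7 | step 13 | methyl 6-{[(1R,2R,3S)-1-ArB-3-ethynyl-5-methyl-2-(propan-2-yl)hexyl]oxy}-4-methoxy-2-oxo-2H-pyran-3-carboxylate | CC(C)C[C@H](C#C)[C@@H](C(C)C)[C@H](c1c(OC)c(C(=O)OC)c(OC)c(C(=O)OC)c1OC)Oc1cc(OC)c(C(=O)OC)c(=O)o1
F8 | step 13 | pinacol alkynylboronate of F7 (boron on the terminal alkyne carbon; stereocentres as in F7) | CC(C)C[C@H](C#CB1OC(C)(C)C(C)(C)O1)[C@@H](C(C)C)[C@H](c1c(OC)c(C(=O)OC)c(OC)c(C(=O)OC)c1OC)Oc1cc(OC)c(C(=O)OC)c(=O)o1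
F9 | step 13 | methyl (2R,3R,4S)-2-ArB-7-methoxy-4-(2-methylpropyl)-3-(propan-2-yl)-5-(4,4,5,5-tetramethyl-1,3,2-dioxaborolan-2-yl)-3,4-dihydro-2H-chromene-6-carboxylate | CC(C)C[C@@H]1c2c(B3OC(C)(C)C(C)(C)O3)c(C(=O)OC)c(OC)cc2O[C@@H](c2c(OC)c(C(=O)OC)c(OC)c(C(=O)OC)c2OC)[C@@H]1C(C)C
F10 | step 9 | lithium (4R,5R)-5-ArB-3-(2-methylpropyl)-4-(propan-2-yl)-4,5-dihydrofuran-2-olate | [Li+].CC(C)CC1=C([O-])O[C@@H](c2c(OC)c(C(=O)OC)c(OC)c(C(=O)OC)c2OC)[C@@H]1C(C)C
A1 | alternative 1 | 4,4,5,5-tetramethyl-2-(2,4,6-trimethoxyphenyl)-1,3,2-dioxaborolane | COc1cc(OC)c(B2OC(C)(C)C(C)(C)O2)c(OC)c1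
A2 | alternative 1 | 3-methylbutyl N,N-di(propan-2-yl)carbamate | CC(C)CCOC(=O)N(C(C)C)C(C)C
A3 | alternative 1 | 2-methylpropyl 2,4,6-tri(propan-2-yl)benzoate | CC(C)COC(=O)c1c(C(C)C)cc(C(C)C)cc1C(C)C
A4 | alternative 1 | 2-[(3R,4S)-2,6-dimethyl-4-(2,4,6-trimethoxyphenyl)heptan-3-yl]-4,4,5,5-tetramethyl-1,3,2-dioxaborolane | CC(C)C[C@H](c1c(OC)cc(OC)cc1OC)[C@@H](C(C)C)B1OC(C)(C)C(C)(C)O1
A5 | alternative 2 | 3,5-dimethoxy-2-(trimethylsilyl)phenyl trifluoromethanesulfonate | COc1cc(OC)c([Si](C)(C)C)c(OS(=O)(=O)C(F)(F)F)c1
A6 | alternative 2 | (1E)-5-methyl-2-(propan-2-yl)-1-(2,4,6-trimethoxyphenyl)hex-1-en-3-one | CC(C)CC(=O)/C(C(C)C)=C/c1c(OC)cc(OC)cc1OC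
A7 | alternative 2 | 5,7-dimethoxy-4-(2-methylpropyl)-3-(propan-2-yl)-2-(2,4,6-trimethoxyphenyl)-2H-chromene (racemic at C2) | CC(C)CC1=C(C(C)C)C(c2c(OC)cc(OC)cc2OC)Oc2cc(OC)cc(OC)c12
A8 | alternative 3 | hexahydroxy 1,3-diarylpropane, ring B–CH2–CH(i-Pr)–CH(i-Bu)–ring A, C3 and C4 configured as in 31 | CC(C)C[C@H](c1c(O)cc(O)cc1O)[C@@H](C(C)C)Cc1c(O)cc(O)cc1O
A9 | alternative 3 | (2R,3R,4S)-4-(2-methylpropyl)-3-(propan-2-yl)-2-(2,4,6-trihydroxyphenyl)-3,4-dihydro-2H-chromene-5,7-diol | CC(C)C[C@@H]1c2c(O)cc(O)cc2O[C@@H](c2c(O)cc(O)cc2O)[C@@H]1C(C)C
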